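**Plan**
- Retrosynthesis: the two aryl silyl ethers come off last, then ring A is cut at C8a–C8, C7–C8, C5–C6 and C4a–C5. Ring A carries O on C5, C7 and C8a and H on C6 and C8, which is the pattern given by a vinylketene C4a=C8a–C8H=C5=O (from a 6-diazoacetyl-dihydropyran-4-one, ring C) and the ynol ether HC6≡C7–OSi.
- Ring C is cut at O1–C8a (cyclodehydration) and C2–C3 (vinylogous aldol) into the B-ring aldehyde and ethyl 2,4-dioxopentanoate. C8 comes from diazomethane.
- The aldehyde is cut at C2'–prenyl (Stille coupling) and at the dimethylpyran ring D (aryl propargyl ether Claisen cascade), back to 6-bromovanillin.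
- Forward order of rings: B (bought), then D (chromene), then C (dihydropyranone), then A (benzannulation).
- Stereochemistry: the only stereocentre, C2 (S), is set by the (S)-BINOL–Ti(IV)-catalysed aldol. Every later step avoids base strong enough to open ring C.

Key step: step 11

Assumption: flavanone numbering is used (ring A C4a–C8a, ring C O1–C4, ring B primed); Ar = 2,2-dimethyl-5-(3-methylbut-2-en-1-yl)-8-(triisopropylsilyloxy)-2H-chromen-6-yl; (triisopropylsilyloxy)ethyne is taken not to be a catalogue item and is made in step 10; ethereal diazomethane is generated from N-methyl-N-nitroso-p-toluenesulfonamide/KOH just before use.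

**Step 1**
Reactants: 1 6-bromovanillin (2-bromo-4-hydroxy-5-methoxybenzaldehyde)
Product: 2 2-bromo-4,5-dihydroxybenzaldehyde
Conditions: AlCl3, pyridine, CH2Cl2, reflux; then aq HCl
Reagents that add atoms: none
Why: Chelation-assisted demethylation of a guaiacol (AlCl3–pyridine), in which aluminium bridges the free 4-O and the methoxy oxygen so that only this O–CH3 bond is cleaved and CHO and C–Br are untouched.

**Step 2**
Reactants: 2 2-bromo-4,5-dihydroxybenzaldehyde; 3 3-chloro-3-methylbut-1-yne
Product: 4 2-bromo-5-hydroxy-4-[(2-methylbut-3-yn-2-yl)oxy]benzaldehyde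
Conditions: DBU (1.1 equiv), CuCl2·2H2O (1 mol%), MeCN, 0 °C, argon
Reagents that add atoms: none
Why: Copper-catalysed propargylic etherification of a phenoxide; with one equivalent of base only the 4-OH (para to CHO, by far the more acidic) is ionised, so the ether should form at O4 as in the known 4-O-selective alkylations of 3,4-dihydroxybenzaldehydes.

**Step 3**
Reactants: 4 2-bromo-5-hydroxy-4-[(2-methylbut-3-yn-2-yl)oxy]benzaldehyde
Product: 5 2-bromo-4-[(2-methylbut-3-yn-2-yl)oxy]-5-(triisopropylsilyloxy)benzaldehyde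
Conditions: TIPSOTf, 2,6-lutidine, CH2Cl2, 0 °C
Reagents that add atoms: triisopropylsilyl triflate, CC(C)[Si](C(C)C)(C(C)C)OS(=O)(=O)C(F)(F)F
Why: Standard silylation of a hindered phenol; TIPS is chosen because it should withstand the thermal, palladium, Lewis acid, TFA and tin hydroxide steps and leave together with the 7-O-TIPS group at the end.

**Step 4**
Reactants: 5 2-bromo-4-[(2-methylbut-3-yn-2-yl)oxy]-5-(triisopropylsilyloxy)benzaldehyde
Product: 6 5-bromo-2,2-dimethyl-8-(triisopropylsilyloxy)-2H-chromene-6-carbaldehyde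
Conditions: o-xylene, 140 °C
Reagents that add atoms: none
Why: Aryl propargyl ether Claisen rearrangement, 1,5-H shift and oxa-6π electrocyclisation (the standard 2,2-dimethylchromene synthesis); C3 is the only free ortho position because C5 carries OTIPS, so only one regioisomer can form.

**Step 5**
Reactants: 6 5-bromo-2,2-dimethyl-8-(triisopropylsilyloxy)-2H-chromene-6-carbaldehyde; 7 tributyl(3-methylbut-2-en-1-yl)stannane
Product: 8 2,2-dimethyl-5-(3-methylbut-2-en-1-yl)-8-(triisopropylsilyloxy)-2H-chromene-6-carbaldehyde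
Conditions: Pd(PPh3)4 (5 mol%), DMF, 90 °C
Reagents that add atoms: none
Why: Stille coupling under neutral conditions that spare CHO and the aryl silyl ether; the ortho formyl group speeds oxidative addition, and the doubly ortho-substituted aryl–Pd should couple at the primary allyl terminus to give the linear prenyl group.

**Step 6**
Reactants: 9 ethyl 2,4-dioxopentanoate
Product: 10 ethyl (2Z)-2,4-bis(trimethylsilyloxy)penta-2,4-dienoate
Conditions: TMSOTf (2.2 equiv), Et3N (2.5 equiv), Et2O, 0 °C to rt
Reagents that add atoms: trimethylsilyl triflate, C[Si](C)(C)OS(=O)(=O)C(F)(F)F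
Why: Double soft enolisation and O-silylation of a 1,3-dicarbonyl compound (standard route to 1,3-bis(silyloxy)dienes); the chelated C2 enol is silylated first, and the remaining methyl ketone can then enolise only towards CH3, which gives the nucleophilic terminal CH2.

**Step 7**
Reactants: 8 2,2-dimethyl-5-(3-methylbut-2-en-1-yl)-8-(triisopropylsilyloxy)-2H-chromene-6-carbaldehyde; 10 ethyl (2Z)-2,4-bis(trimethylsilyloxy)penta-2,4-dienoate
Product: 12 ethyl (2S)-2-Ar-4-oxo-3,4-dihydro-2H-pyran-6-carboxylate, via ethyl (2Z,6S)-6-Ar-4-oxo-2,6-bis(trimethylsilyloxy)hex-2-enoate 11 (not isolated)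
Conditions: (S)-BINOL (20 mol%), Ti(Oi-Pr)4 (10 mol%), 4 Å MS, Et2O, −20 °C; then TFA (1 equiv), CH2Cl2, 0 °C
Reagents that add atoms: none
Why: Ti(IV)–BINOL-catalysed vinylogous Mukaiyama aldol (formal hetero-Diels–Alder) of the diene CH2 terminus with the aldehyde; the (S)-BINOL complex is expected, by analogy with its additions to benzaldehydes, to direct attack to the Si face and set C2 as S (the antipodal ligand is equally available should the sense be opposite), and brief TFA treatment closes ring C by attack of the C2 oxygen on the α-keto ester carbon and loss of the silyl groups, while this mild Lewis acid should not trigger a carbonyl-ene reaction of the ortho prenyl group.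

**Step 8**
Reactants: 12 ethyl (2S)-2-Ar-4-oxo-3,4-dihydro-2H-pyran-6-carboxylate
Product: 14 (2S)-2-Ar-4-oxo-3,4-dihydro-2H-pyran-6-carboxylic acid, via its trimethylstannyl ester 13 (not isolated)
Conditions: Me3SnOH, ClCH2CH2Cl, 70 °C; then cold 5% aq HCl wash
Reagents that add atoms: trimethyltin hydroxide (carboxyl oxygen), C[Sn](C)(C)O
Why: Ester cleavage with trimethyltin hydroxide is close to neutral, so it should avoid C3 deprotonation and the E1cB opening of ring C that would racemise C2, and it spares the aryl TIPS ether that aqueous hydroxide would endanger.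

**Step 9**
Reactants: 14 (2S)-2-Ar-4-oxo-3,4-dihydro-2H-pyran-6-carboxylic acid
Product: 16 (2S)-6-(diazoacetyl)-2-Ar-2,3-dihydro-4H-pyran-4-one, via (2S)-2-Ar-4-oxo-3,4-dihydro-2H-pyran-6-carbonyl chloride 15 (not isolated)
Conditions: 1-chloro-N,N,2-trimethylprop-1-en-1-amine, CH2Cl2, 0 °C; then CH2N2 (1.2 equiv), CaO, Et2O–THF, −20 to 0 °C
Reagents that add atoms: diazomethane, C=[N+]=[N-]; 1-chloro-N,N,2-trimethylprop-1-en-1-amine (Cl of 15 only), CC(C)=C(Cl)N(C)C
Why: Acylation of diazomethane as in the first stage of the Arndt–Eistert sequence; the acid chloride, made under neutral conditions and lacking an α-hydrogen, should be acylated much faster than the trisubstituted, oxygen-donor-bearing C5=C6 bond reacts as a dipolarophile, and CaO as HCl scavenger lets about one equivalent of diazomethane suffice, which suppresses pyrazoline and chloromethyl ketone formation better than a slower mixed anhydride with excess reagent.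

**Step 10**
Reactants: 17 acetylene
Product: 20 (triisopropylsilyloxy)ethyne, via lithium acetylide 18 (not isolated), via lithium ethynolate 19 (not isolated)
Conditions: HC≡CH (excess), n-BuLi, THF, −78 °C; t-BuOOLi (anhydrous t-BuOOH, n-BuLi, THF, −78 °C), −78 to −10 °C; TIPSOTf, −78 to 0 °C
Reagents that add atoms: tert-butyl hydroperoxide, used as its lithium salt (O of 19 and 20), CC(C)(C)OO; triisopropylsilyl triflate, CC(C)[Si](C(C)C)(C(C)C)OS(=O)(=O)C(F)(F)F; n-butyllithium (Li of 18 and 19 only), [Li]CCCC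
Why: Electrophilic oxygenation of a lithium acetylide with lithium tert-butyl peroxide gives the ynolate, and the hard, bulky silyl triflate should silylate it on oxygen (the standard one-flask siloxyalkyne synthesis from terminal alkynes).

**Step 11**
Reactants: 16 (2S)-6-(diazoacetyl)-2-Ar-2,3-dihydro-4H-pyran-4-one; 20 (triisopropylsilyloxy)ethyne
Product: 25 (2S)-5-hydroxy-2-Ar-7-(triisopropylsilyloxy)-2,3-dihydro-4H-chromen-4-one, via vinylketene 21 (not isolated), via 4-vinylcyclobutenone 22 (not isolated), via dienylketene 23 (not isolated), via cyclohexadienone 24 (not isolated)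
Conditions: 20 (3 equiv), degassed ClCH2CH2Cl, blue LED (440 nm), 20 °C; then 80 °C in the dark
Reagents that add atoms: none
Why: Blue light should excite only the diazoketone (chromene, enone and aryl ethers do not absorb above 400 nm), and loss of N2 with 1,2-shift of the pyranone carbon C8a from the acyl carbon to the diazo carbon (photo-Wolff rearrangement, forms C8a–C8) gives vinylketene 21. The nucleophilic CH terminus of 20 attacks the ketene carbonyl carbon and the oxygen-bearing carbon closes onto the ketene α-carbon ([2+2], forms C5–C6 and C7–C8) to give 4-vinylcyclobutenone 22, which should accumulate at 20 °C so that no phenol is present while ketene is being generated. At 80 °C ring strain drives reversible conrotatory 4π opening of the C5–C8 bond to dienylketene 23, ring A closes by disrotatory 6π electrocyclisation of the ketene carbon C5 onto the pyranone α-carbon C4a (forms C4a–C5), and dienone 24, whose C4a–H lies between two carbonyl groups, tautomerises to the hydrogen-bonded phenol 25. The closest known reaction type is the Danheiser benzannulation in its diazoketone version with siloxyalkynes, which gives resorcinol monosilyl ethers. No new stereocentre survives in 25 (those of 22 and 24 are lost on aromatisation), and C2 is a spectator because the medium holds neither acid nor base. The step needs regioselectivity (silyloxy group at C7, meta to the new 5-OH), secured by the polarity match of ketene and ynol ether, and chemoselectivity for the ynol ether over the prenyl and chromene alkenes, secured by its far higher nucleophilicity and its excess, while only the C4a=C8a bond is placed to take part in the 6π closure.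

**Step 12**
Reactants: 25 (2S)-5-hydroxy-2-Ar-7-(triisopropylsilyloxy)-2,3-dihydro-4H-chromen-4-one
Product: 26 (2S)-5,7-dihydroxy-2-[8-hydroxy-2,2-dimethyl-5-(3-methylbut-2-en-1-yl)-2H-chromen-6-yl]-2,3-dihydro-4H-chromen-4-one (CNP0224359.1)
Conditions: HF·pyridine, excess pyridine, THF, 0 °C to rt (plastic vessel)
Reagents that add atoms: none
Why: Fluoride cleavage of both aryl TIPS ethers in a buffered, slightly acidic medium forms no phenoxide or enolate, so retro-oxa-Michael racemisation at C2 should not occur, and the diluted reagent should not protonate the prenyl or chromene double bonds.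

**Compound list**
1 | 6-bromovanillin (2-bromo-4-hydroxy-5-methoxybenzaldehyde) | COc1cc(C=O)c(Br)cc1O | starting material
2 | 2-bromo-4,5-dihydroxybenzaldehyde | O=Cc1cc(O)c(O)cc1Br | intermediate
3 | 3-chloro-3-methylbut-1-yne | C#CC(C)(C)Cl | starting material
4 | 2-bromo-5-hydroxy-4-[(2-methylbut-3-yn-2-yl)oxy]benzaldehyde | O=Cc1cc(O)c(OC(C)(C)C#C)cc1Br | intermediate
5 | 2-bromo-4-[(2-methylbut-3-yn-2-yl)oxy]-5-(triisopropylsilyloxy)benzaldehyde | O=Cc1cc(O[Si](C(C)C)(C(C)C)C(C)C)c(OC(C)(C)C#C)cc1Br | intermediate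
6 | 5-bromo-2,2-dimethyl-8-(triisopropylsilyloxy)-2H-chromene-6-carbaldehyde | O=Cc1cc(O[Si](C(C)C)(C(C)C)C(C)C)c2OC(C)(C)C=Cc2c1Br | intermediate
7 | tributyl(3-methylbut-2-en-1-yl)stannane | CCCC[Sn](CCCC)(CCCC)CC=C(C)C | starting material
8 | 2,2-dimethyl-5-(3-methylbut-2-en-1-yl)-8-(triisopropylsilyloxy)-2H-chromene-6-carbaldehyde | O=Cc1cc(O[Si](C(C)C)(C(C)C)C(C)C)c2OC(C)(C)C=Cc2c1CC=C(C)C | intermediate
9 | ethyl 2,4-dioxopentanoate | CCOC(=O)C(=O)CC(C)=O | starting material
10 | ethyl (2Z)-2,4-bis(trimethylsilyloxy)penta-2,4-dienoate | CCOC(=O)/C(O[Si](C)(C)C)=C/C(=C)O[Si](C)(C)C | intermediate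
11 | ethyl (2Z,6S)-6-Ar-4-oxo-2,6-bis(trimethylsilyloxy)hex-2-enoate, not isolated | CCOC(=O)/C(O[Si](C)(C)C)=C/C(=O)C[C@H](O[Si](C)(C)C)c1cc(O[Si](C(C)C)(C(C)C)C(C)C)c2OC(C)(C)C=Cc2c1CC=C(C)C | intermediate
12 | ethyl (2S)-2-Ar-4-oxo-3,4-dihydro-2H-pyran-6-carboxylate | CCOC(=O)C1=CC(=O)C[C@@H](c2cc(O[Si](C(C)C)(C(C)C)C(C)C)c3OC(C)(C)C=Cc3c2CC=C(C)C)O1 | intermediate
13 | trimethylstannyl (2S)-2-Ar-4-oxo-3,4-dihydro-2H-pyran-6-carboxylate, not isolated | C[Sn](C)(C)OC(=O)C1=CC(=O)C[C@@H](c2cc(O[Si](C(C)C)(C(C)C)C(C)C)c3OC(C)(C)C=Cc3c2CC=C(C)C)O1 | intermediate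
14 | (2S)-2-Ar-4-oxo-3,4-dihydro-2H-pyran-6-carboxylic acid | OC(=O)C1=CC(=O)C[C@@H](c2cc(O[Si](C(C)C)(C(C)C)C(C)C)c3OC(C)(C)C=Cc3c2CC=C(C)C)O1 | intermediate
15 | (2S)-2-Ar-4-oxo-3,4-dihydro-2H-pyran-6-carbonyl chloride, not isolated | ClC(=O)C1=CC(=O)C[C@@H](c2cc(O[Si](C(C)C)(C(C)C)C(C)C)c3OC(C)(C)C=Cc3c2CC=C(C)C)O1 | intermediate
16 | (2S)-6-(diazoacetyl)-2-Ar-2,3-dihydro-4H-pyran-4-one | [N-]=[N+]=CC(=O)C1=CC(=O)C[C@@H](c2cc(O[Si](C(C)C)(C(C)C)C(C)C)c3OC(C)(C)C=Cc3c2CC=C(C)C)O1 | intermediate
17 | acetylene | C#C | starting material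
18 | lithium acetylide, not isolated | [Li+].[C-]#C | intermediate
19 | lithium ethynolate, not isolated | [Li+].[O-]C#C | intermediate
20 | (triisopropylsilyloxy)ethyne | C#CO[Si](C(C)C)(C(C)C)C(C)C | intermediate
21 | vinylketene, (2S)-2-Ar-6-(2-oxoethenyl)-2,3-dihydro-4H-pyran-4-one, not isolated | O=C=CC1=CC(=O)C[C@@H](c2cc(O[Si](C(C)C)(C(C)C)C(C)C)c3OC(C)(C)C=Cc3c2CC=C(C)C)O1 | intermediate
22 | 4-[(2S)-2-Ar-4-oxo-3,4-dihydro-2H-pyran-6-yl]-3-(triisopropylsilyloxy)cyclobut-2-en-1-one (both epimers at the cyclobutenone C4), not isolated | O=C4C=C(O[Si](C(C)C)(C(C)C)C(C)C)C4C1=CC(=O)C[C@@H](c2cc(O[Si](C(C)C)(C(C)C)C(C)C)c3OC(C)(C)C=Cc3c2CC=C(C)C)O1 | intermediate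
23 | dienylketene, (2S)-2-Ar-6-[4-oxo-2-(triisopropylsilyloxy)buta-1,3-dien-1-yl]-2,3-dihydro-4H-pyran-4-one (ketene chain and pyranone cis on C7=C8), not isolated | O=C=C/C(O[Si](C(C)C)(C(C)C)C(C)C)=C\C1=CC(=O)C[C@@H](c2cc(O[Si](C(C)C)(C(C)C)C(C)C)c3OC(C)(C)C=Cc3c2CC=C(C)C)O1 | intermediate
24 | (2S)-2-Ar-7-(triisopropylsilyloxy)-2,3-dihydro-4aH-chromene-4,5-dione (keto tautomer of 25, C4a undefined), not isolated | O=C1C[C@@H](c2cc(O[Si](C(C)C)(C(C)C)C(C)C)c3OC(C)(C)C=Cc3c2CC=C(C)C)OC2=CC(O[Si](C(C)C)(C(C)C)C(C)C)=CC(=O)C12 | intermediate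
25 | (2S)-5-hydroxy-2-Ar-7-(triisopropylsilyloxy)-2,3-dihydro-4H-chromen-4-one | O=C1C[C@@H](c2cc(O[Si](C(C)C)(C(C)C)C(C)C)c3OC(C)(C)C=Cc3c2CC=C(C)C)Oc2cc(O[Si](C(C)C)(C(C)C)C(C)C)cc(O)c12 | intermediate
26 | (2S)-5,7-dihydroxy-2-[8-hydroxy-2,2-dimethyl-5-(3-methylbut-2-en-1-yl)-2H-chromen-6-yl]-2,3-dihydro-4H-chromen-4-one | CC(C)=CCc1c([C@@H]2CC(=O)c3c(O)cc(O)cc3O2)cc(O)c2c1C=CC(C)(C)O2 | target

**Step count**
- Total: 12 steps; steps 6 and 10 are side branches.
- Longest linear sequence: 10 steps from 6-bromovanillin (steps 1–5, 7–9, 11, 12).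

**Steps most likely to fail**

**1. Step 11.**
- What may go wrong: the acyl- and oxygen-substituted vinylketene may dimerise or be trapped by adventitious nucleophiles faster than it undergoes the [2+2]. The terminal ynol ether may isomerise to the silylketene on heating. The 4π/6π sequence may stall at the cyclobutenone stage.
- Fallback: this gives up the benzannulation and takes ring A from a phloroglucinol. It sets out from aldehyde 8 and comes back at 25. Commercial 2,4,6-trihydroxyacetophenone is silylated with one equivalent of TIPSCl and imidazole at the 4-OH, the hydroxyl not engaged with the ketone, to give 1-[2,6-dihydroxy-4-(triisopropylsilyloxy)phenyl]ethanone F1. Pyrrolidine-catalysed Claisen–Schmidt condensation of F1 with 8 in ethanol should give (E)-1-[2,6-dihydroxy-4-(triisopropylsilyloxy)phenyl]-3-Ar-prop-2-en-1-one F2. This chalcone closes by oxa-Michael addition under the same conditions to racemic 5-hydroxy-2-Ar-7-(triisopropylsilyloxy)chroman-4-one F3. Preparative HPLC on a chiral stationary phase separates 25 from its (2R)-enantiomer F4, which can be re-equilibrated through F2 with mild base and recycled.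

**2. Step 7.**
- What may go wrong: turnover may be slow with the hindered, electron-rich aldehyde. Facial selectivity may be poor because the ester-bearing diene is less nucleophilic than the dienes for which the catalyst type is established. Partial ionisation of the p-alkoxybenzylic C–O bond during the TFA treatment would erode the enantiomeric purity.
- Fallback: this replaces catalysis by a reagent-controlled boron aldol through a closed transition state. It sets out from 9 and 8 and comes back at 12. Diketoester 9 is O-methylated at its C2 enol (trimethyl orthoformate, catalytic TsOH, MeOH) to give ethyl (2Z)-2-methoxy-4-oxopent-2-enoate F5, which can enolise only towards CH3. Its diisopinocampheylboron enolate (the Ipc2BCl antipode that attacks the Si face, Et3N, Et2O) is added to 8 at −78 °C to give ethyl (2Z,6S)-6-Ar-6-hydroxy-2-methoxy-4-oxohex-2-enoate F6. PPTS then closes ring C by oxa-Michael addition and elimination of methanol, giving 12 without exposure to strong acid.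

**3. Step 10.**
- What may go wrong: monolithium acetylide may disproportionate on warming before it is oxygenated. The unhindered carbon terminus of the parent ynolate may be silylated in competition with oxygen. The terminal silyl ynol ether may be lost through volatility or isomerisation during isolation.
- Fallback: this changes the ketenophile to a tert-alkyl ynol ether whose triple bond is made by elimination, so no ambident ynolate is involved. It sets out from diazoketone 16 and comes back at 26. Potassium tert-butoxide and trichloroethylene (addition to dichloroacetylene formed in situ) give (E)-1,2-dichlorovinyl tert-butyl ether F7. Two equivalents of n-BuLi at −78 °C followed by methanol convert it into tert-butoxyethyne F8. This is used cold under the irradiation conditions of step 11, and its excess is removed in vacuo before the 80 °C stage, to give (2S)-7-tert-butoxy-5-hydroxy-2-Ar-chroman-4-one F9. Brief exposure to TFA in CH2Cl2 at 0 °C cleaves the activated aryl tert-butyl ether to (2S)-5,7-dihydroxy-2-Ar-chroman-4-one F10. The conditions of step 12 then remove the remaining TIPS group to give 26.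

**Further compounds**
F1 | step 11 | 1-[2,6-dihydroxy-4-(triisopropylsilyloxy)phenyl]ethanone | CC(=O)c1c(O)cc(O[Si](C(C)C)(C(C)C)C(C)C)cc1O
F2 | step 11 | (E)-1-[2,6-dihydroxy-4-(triisopropylsilyloxy)phenyl]-3-Ar-prop-2-en-1-one | O=C(/C=C/c1cc(O[Si](C(C)C)(C(C)C)C(C)C)c2OC(C)(C)C=Cc2c1CC=C(C)C)c1c(O)cc(O[Si](C(C)C)(C(C)C)C(C)C)cc1O
F3 | step 11 | racemic 5-hydroxy-2-Ar-7-(triisopropylsilyloxy)chroman-4-one | O=C1CC(c2cc(O[Si](C(C)C)(C(C)C)C(C)C)c3OC(C)(C)C=Cc3c2CC=C(C)C)Oc2cc(O[Si](C(C)C)(C(C)C)C(C)C)cc(O)c12
F4 | step 11 | (2R)-5-hydroxy-2-Ar-7-(triisopropylsilyloxy)chroman-4-one | O=C1C[C@H](c2cc(O[Si](C(C)C)(C(C)C)C(C)C)c3OC(C)(C)C=Cc3c2CC=C(C)C)Oc2cc(O[Si](C(C)C)(C(C)C)C(C)C)cc(O)c12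
F5 | step 7 | ethyl (2Z)-2-methoxy-4-oxopent-2-enoate | CCOC(=O)/C(OC)=C/C(C)=O
F6 | step 7 | ethyl (2Z,6S)-6-Ar-6-hydroxy-2-methoxy-4-oxohex-2-enoate | CCOC(=O)/C(OC)=C/C(=O)C[C@H](O)c1cc(O[Si](C(C)C)(C(C)C)C(C)C)c2OC(C)(C)C=Cc2c1CC=C(C)C
F7 | step 10 | (E)-1,2-dichlorovinyl tert-butyl ether | CC(C)(C)O/C(Cl)=C\Cl
F8 | step 10 | tert-butoxyethyne | CC(C)(C)OC#C
F9 | step 10 | (2S)-7-tert-butoxy-5-hydroxy-2-Ar-chroman-4-one | O=C1C[C@@H](c2cc(O[Si](C(C)C)(C(C)C)C(C)C)c3OC(C)(C)C=Cc3c2CC=C(C)C)Oc2cc(OC(C)(C)C)cc(O)c12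
F10 | step 10 | (2S)-5,7-dihydroxy-2-Ar-chroman-4-one | O=C1C[C@@H](c2cc(O[Si](C(C)C)(C(C)C)C(C)C)c3OC(C)(C)C=Cc3c2CC=C(C)C)Oc2cc(O)cc(O)c12
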